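**Plan**
Ring B is numbered C1 (carboxyl carbon), C2 (OH), C3 (aroyloxy), C4 (OH), C5 (H), C6 (propyl); ring A is the 2,4-dimethoxy-6-propylbenzoyl unit.
Retrosynthesis: the benzyl ester of the ring B acid is cut last; ring B is taken back to a cyclohexane-1,3-dione and opened at C1-C6 and C2-C3, leaving dibenzyl malonate and an (E)-1-aroyloxyhept-3-en-2-one. That enone is cut at its CH2-O bond and its C=C bond (ring A acid, butanal, a chloroacetyl ylide), and the ring A acid at its aryl-carboxyl bond (divarinol).
Enabling feature: in ring B the carboxyl-bearing C1 lies next to the propyl-bearing C6, and C2, C3 and C4 carry three contiguous oxygens. C1/C2 with the carboxyl therefore map onto a malonate, and C3-C6 onto an enone whose alpha-prime carbon already carries the C3 oxygen, acylated by ring A.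
Forward: ring A acid from divarinol (steps 1-3), chain assembly by Wittig reaction and carboxylate alkylation (steps 4-5), ring B closed by Michael-Claisen annulation (step 6), aromatized (step 7), benzyl ester removed (step 8).
Stereochemistry: the target is achiral; the two sp3 centres formed in step 6 are racemic and are erased in step 7.

Key step: step 6

Remark: the chloroacetyl ylide used in step 4 is taken as a purchased reagent (it is otherwise made from 1,3-dichloroacetone and PPh3).

**Step 1**
Reactants: 1 5-propylbenzene-1,3-diol (divarinol)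
Product: 2 1,3-dimethoxy-5-propylbenzene
Conditions: MeI (2.5 equiv), K2CO3, DMF, rt
Reagents that add atoms: iodomethane, CI
Why: Williamson ether synthesis, in which both phenoxides formed by K2CO3 are methylated by MeI, a routine transformation of resorcinols.

**Step 2**
Reactants: 2 1,3-dimethoxy-5-propylbenzene
Product: 4 2,4-dimethoxy-6-propylbenzaldehyde, via aryl iminium salt 3 (not isolated)
Conditions: POCl3, DMF, 0 °C to 80 °C; then H2O
Reagents that add atoms: N,N-dimethylformamide, CN(C)C=O; water, O
Why: Vilsmeier-Haack formylation, in which the chloroiminium ion should attack the ring carbon para to one methoxy and ortho to the other (the two such positions are equivalent) in preference to the more crowded carbon between the methoxy groups, and iminium salt 3 is hydrolysed on aqueous work-up.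

**Step 3**
Reactants: 4 2,4-dimethoxy-6-propylbenzaldehyde
Product: 5 2,4-dimethoxy-6-propylbenzoic acid
Conditions: NaClO2, NaH2PO4, 2-methylbut-2-ene, t-BuOH/H2O, rt
Reagents that add atoms: sodium chlorite, [Na+].[O-]Cl=O
Why: Pinnick oxidation, in which chlorous acid converts the hindered aryl aldehyde into the acid while 2-methylbut-2-ene traps HOCl so that the electron-rich ring is not chlorinated.

**Step 4**
Reactants: 6 butanal; 7 1-chloro-3-(triphenylphosphoranylidene)propan-2-one
Product: 8 (E)-1-chlorohept-3-en-2-one
Conditions: THF, 60 °C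
Reagents that add atoms: none
Why: Wittig olefination with a ketone-stabilized ylide, which should give the E-enone selectively and leaves the chloromethyl group untouched.

**Step 5**
Reactants: 5 2,4-dimethoxy-6-propylbenzoic acid; 8 (E)-1-chlorohept-3-en-2-one
Product: 10 (E)-2-oxohept-3-en-1-yl 2,4-dimethoxy-6-propylbenzoate, via caesium carboxylate 9 (not isolated)
Conditions: Cs2CO3 (0.5 equiv), MeOH, rt, evaporate; then 8, DMF, 0 °C to rt
Reagents that add atoms: none
Why: SN2 displacement of the activated alpha-chloro ketone chloride by the caesium carboxylate (carboxylate O-alkylation), the reliable way to esterify a di-ortho-substituted benzoic acid because its hindered carbonyl carbon is not the site of attack.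

**Step 6**
Reactants: 10 (E)-2-oxohept-3-en-1-yl 2,4-dimethoxy-6-propylbenzoate; 11 dibenzyl malonate
Product: 13 (±)-trans-benzyl 3-(2,4-dimethoxy-6-propylbenzoyloxy)-2-hydroxy-4-oxo-6-propylcyclohex-2-ene-1-carboxylate, via open-chain Michael adduct 12 (not isolated)
Conditions: 11, NaH (1.1 equiv), BnOH (0.1 equiv), THF, 0 °C; add 10, 0 °C to rt; then 60 °C; cold 1 M HCl
Reagents that add atoms: none
Why: Sodium dibenzyl malonate should add to the beta carbon of enone 10 (Michael addition) to give adduct 12; proton exchange then supplies a small share of the ketone enolate on the acyloxy-bearing methylene, which attacks one benzyl ester and expels benzyl oxide (Claisen condensation of the Dieckmann type), so that bonds C1-C6 and C2-C3 of ring B form in one flask. The closest known reaction is the malonate/alk-3-en-2-one Michael-Claisen annulation to 6-alkyl-2,4-dioxocyclohexanecarboxylates, which also tolerates alpha-prime-substituted enones; the acyloxy group on the nucleophilic methylene is the extension and makes that carbon more acidic. Ring B closes by a 6-(enolendo)-exo-trig attack of the enolate carbon on the ester carbonyl, a favoured mode. C6 arises in the conjugate addition without control (racemate) and C1 equilibrates as a beta-keto ester centre to the trans arrangement; both become sp2 in step 7, so neither needs control. The step needs the Claisen closure to start from the acyloxymethylene and the aroyl ester to survive: the other alpha carbon could only close a four-membered ring, the di-ortho-substituted benzoate is shielded against benzyl oxide and enolate attack, no foreign alkoxide is present, and the product leaves all equilibria as its stabilized 1,3-dione enolate.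

**Step 7**
Reactants: 13 (±)-trans-benzyl 3-(2,4-dimethoxy-6-propylbenzoyloxy)-2-hydroxy-4-oxo-6-propylcyclohex-2-ene-1-carboxylate
Product: 15 benzyl 3-(2,4-dimethoxy-6-propylbenzoyloxy)-2,4-dihydroxy-6-propylbenzoate, via bromo dione 14 (not isolated)
Conditions: Br2 (1.0 equiv), DMF, 0 °C; then Li2CO3, 60 °C
Reagents that add atoms: none
Why: Halogenation-dehydrohalogenation aromatization of a 2,4-dioxocyclohexanecarboxylate, in which the enol is brominated at C3 to give 14, whose dienol (C1=C2, C4=C5) holds Br on C3 and H on C6 in a 1,4-relation and should lose HBr to the arene, while Li2CO3 takes up HBr so that the benzyl ester is spared.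

**Step 8**
Reactants: 15 benzyl 3-(2,4-dimethoxy-6-propylbenzoyloxy)-2,4-dihydroxy-6-propylbenzoate
Product: 16 3-(2,4-dimethoxy-6-propylbenzoyloxy)-2,4-dihydroxy-6-propylbenzoic acid
Conditions: H2 (1 atm), Pd/C, EtOAc, rt
Reagents that add atoms: none
Why: Hydrogenolysis of the benzyl ester over palladium on carbon under neutral conditions at rt, which should leave the hindered aryl ester, the methyl ethers and the free phenols untouched and avoids the heat or base that could cause decarboxylation or acyl migration.

**Compound list**
1 | 5-propylbenzene-1,3-diol (divarinol) | CCCc1cc(O)cc(O)c1 | starting material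
2 | 1,3-dimethoxy-5-propylbenzene | CCCc1cc(OC)cc(OC)c1 | intermediate
3 | (2,4-dimethoxy-6-propylphenyl)methylidene-dimethyliminium dichlorophosphate | CCCc1cc(OC)cc(OC)c1C=[N+](C)C.[O-]P(=O)(Cl)Cl | intermediate
4 | 2,4-dimethoxy-6-propylbenzaldehyde | CCCc1cc(OC)cc(OC)c1C=O | intermediate
5 | 2,4-dimethoxy-6-propylbenzoic acid | CCCc1cc(OC)cc(OC)c1C(=O)O | intermediate
6 | butanal | CCCC=O | starting material
7 | 1-chloro-3-(triphenylphosphoranylidene)propan-2-one | O=C(CCl)C=P(c1ccccc1)(c1ccccc1)c1ccccc1 | starting material
8 | (E)-1-chlorohept-3-en-2-one | CCC/C=C/C(=O)CCl | intermediate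
9 | caesium 2,4-dimethoxy-6-propylbenzoate | CCCc1cc(OC)cc(OC)c1C(=O)[O-].[Cs+] | intermediate
10 | (E)-2-oxohept-3-en-1-yl 2,4-dimethoxy-6-propylbenzoate | CCC/C=C/C(=O)COC(=O)c1c(CCC)cc(OC)cc1OC | intermediate
11 | dibenzyl malonate | O=C(CC(=O)OCc1ccccc1)OCc1ccccc1 | starting material
12 | dibenzyl 2-[1-(2,4-dimethoxy-6-propylbenzoyloxy)-2-oxoheptan-4-yl]propanedioate (racemic; present as its sodium enolate) | CCCC(CC(=O)COC(=O)c1c(CCC)cc(OC)cc1OC)C(C(=O)OCc1ccccc1)C(=O)OCc1ccccc1 | intermediate
13 | (±)-trans-benzyl 3-(2,4-dimethoxy-6-propylbenzoyloxy)-2-hydroxy-4-oxo-6-propylcyclohex-2-ene-1-carboxylate (one enantiomer drawn) | CCC[C@@H]1CC(=O)C(OC(=O)c2c(CCC)cc(OC)cc2OC)=C(O)[C@H]1C(=O)OCc1ccccc1 | intermediate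
14 | benzyl 3-bromo-3-(2,4-dimethoxy-6-propylbenzoyloxy)-2,4-dioxo-6-propylcyclohexane-1-carboxylate (mixture of diastereomers) | CCCC1CC(=O)C(Br)(OC(=O)c2c(CCC)cc(OC)cc2OC)C(=O)C1C(=O)OCc1ccccc1 | intermediate
15 | benzyl 3-(2,4-dimethoxy-6-propylbenzoyloxy)-2,4-dihydroxy-6-propylbenzoate | CCCc1cc(OC)cc(OC)c1C(=O)Oc1c(O)cc(CCC)c(C(=O)OCc2ccccc2)c1O | intermediate
16 | 3-(2,4-dimethoxy-6-propylbenzoyloxy)-2,4-dihydroxy-6-propylbenzoic acid (CNP0211929.0) | CCCc1cc(OC)cc(OC)c1C(=O)Oc1c(O)cc(CCC)c(C(=O)O)c1O | target

**Step count**
Total: 8 steps. Longest linear sequence: 7 steps (1, 2, 3, 5, 6, 7, 8, from divarinol); step 4 is a one-step side branch.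

**Steps most likely to fail**

Step 7. Bromine transfer from the transient bromo dione to the electron-rich rings, or loss of the aroyl group from the carbon that carries both bromine and acyloxy, may outrun the 1,4-loss of HBr. The fallback replaces electrophilic halogenation at C3 by a selenoxide elimination and sets out from 13. Two equivalents of LiN(SiMe3)2 in THF at -78 °C should form the dianion (1,3-dione enolate plus ester-stabilized carbanion at C1), which PhSeBr should trap at C1 anti to the propyl group. This would give (±)-benzyl 3-(2,4-dimethoxy-6-propylbenzoyloxy)-2-hydroxy-4-oxo-1-(phenylselanyl)-6-propylcyclohex-2-ene-1-carboxylate F1. Oxidation with H2O2 in CH2Cl2/pyridine at 0 °C would give the selenoxide (±)-benzyl 3-(2,4-dimethoxy-6-propylbenzoyloxy)-2-hydroxy-4-oxo-1-(phenylseleninyl)-6-propylcyclohex-2-ene-1-carboxylate F2. Its syn-elimination with the C6 hydrogen and enolization of the resulting dienone return the route to 15.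

Step 6. Transfer of the aroyl group from the central oxygen to benzyl oxide or to an enolate oxygen, or stalling at the open-chain adduct, may prevent ring closure. The fallback closes ring B without the oxygen on C3 and introduces it afterwards; it sets out from 11 and uses acid 5. The parent annulation of 11 with purchased (E)-hept-3-en-2-one F3 under the same base (NaH, THF, 0 to 60 °C) should pass through the open-chain adduct dibenzyl 2-(2-oxoheptan-4-yl)propanedioate F4. Claisen closure would give (±)-trans-benzyl 2-hydroxy-4-oxo-6-propylcyclohex-2-ene-1-carboxylate F5. Diazo transfer with 4-acetamidobenzenesulfonyl azide and Et3N in MeCN at the doubly activated C3 would give (±)-trans-benzyl 3-diazo-2,4-dioxo-6-propylcyclohexane-1-carboxylate F6. O-H insertion of the carbenoid generated with catalytic Rh2(OAc)4 into acid 5 (CH2Cl2, 40 °C) would then place the aroyloxy group on C3 and return the route to 13.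

Step 5. Conjugate addition or oligomerization of the volatile, labile chloro enone under the basic carboxylate, or its loss on handling, may erode the coupling. The fallback makes the ester bond first on a simple dihaloketone and forms the alkene last; it sets out from 5 (through its caesium salt 9). Alkylation of 9 with an excess of 1,3-dichloroacetone in DMF should give 3-chloro-2-oxopropyl 2,4-dimethoxy-6-propylbenzoate F7. PPh3 in toluene at 60 °C would give [3-(2,4-dimethoxy-6-propylbenzoyloxy)-2-oxopropyl]triphenylphosphonium chloride F8. Aqueous Na2CO3 would then give the ylide 2-oxo-3-(triphenylphosphoranylidene)propyl 2,4-dimethoxy-6-propylbenzoate F9. Its Wittig reaction with butanal 6 (THF, 60 °C) returns the route to 10.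

**Further compounds**
F1 | step 7 | (±)-benzyl 3-(2,4-dimethoxy-6-propylbenzoyloxy)-2-hydroxy-4-oxo-1-(phenylselanyl)-6-propylcyclohex-2-ene-1-carboxylate (selenium trans to propyl) | CCC[C@@H]1CC(=O)C(OC(=O)c2c(CCC)cc(OC)cc2OC)=C(O)[C@]1([Se]c1ccccc1)C(=O)OCc1ccccc1
F2 | step 7 | (±)-benzyl 3-(2,4-dimethoxy-6-propylbenzoyloxy)-2-hydroxy-4-oxo-1-(phenylseleninyl)-6-propylcyclohex-2-ene-1-carboxylate (mixture at selenium) | CCC[C@@H]1CC(=O)C(OC(=O)c2c(CCC)cc(OC)cc2OC)=C(O)[C@]1([Se](=O)c1ccccc1)C(=O)OCc1ccccc1
F3 | step 6 | (E)-hept-3-en-2-one | CCC/C=C/C(C)=O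
F4 | step 6 | dibenzyl 2-(2-oxoheptan-4-yl)propanedioate (racemic) | CCCC(CC(C)=O)C(C(=O)OCc1ccccc1)C(=O)OCc1ccccc1
F5 | step 6 | (±)-trans-benzyl 2-hydroxy-4-oxo-6-propylcyclohex-2-ene-1-carboxylate | CCC[C@@H]1CC(=O)C=C(O)[C@H]1C(=O)OCc1ccccc1
F6 | step 6 | (±)-trans-benzyl 3-diazo-2,4-dioxo-6-propylcyclohexane-1-carboxylate | CCC[C@@H]1CC(=O)C(=[N+]=[N-])C(=O)[C@H]1C(=O)OCc1ccccc1
F7 | step 5 | 3-chloro-2-oxopropyl 2,4-dimethoxy-6-propylbenzoate | CCCc1cc(OC)cc(OC)c1C(=O)OCC(=O)CCl
F8 | step 5 | [3-(2,4-dimethoxy-6-propylbenzoyloxy)-2-oxopropyl]triphenylphosphonium chloride | CCCc1cc(OC)cc(OC)c1C(=O)OCC(=O)C[P+](c1ccccc1)(c1ccccc1)c1ccccc1.[Cl-]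
F9 | step 5 | 2-oxo-3-(triphenylphosphoranylidene)propyl 2,4-dimethoxy-6-propylbenzoate | CCCc1cc(OC)cc(OC)c1C(=O)OCC(=O)C=P(c1ccccc1)(c1ccccc1)c1ccccc1
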